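The plan cuts the C7=C8 olefin of the 2,9-dioxabicyclo[3.3.1]nona-3,7-diene core. Ring B (O9–C1–C8=C7–C6–C5) shares only the C5–O9–C1 unit with ring A (C1–O2–C3=C4–C5–O9). Its remaining carbons hang as two 1,3-cis arms on ring A. Ring A is therefore built first, as a 1,3-dioxan-4-one from a β-hydroxy acid and ethyl isopropenyl ketone. Ring-closing metathesis of the butenyl and isopropenyl arms closes ring B in one operation. Only the ketal epimer with cis arms can react, which secures quaternary C1. The lactone carbonyl (C3) then brings in the side chain by methylenation, carbonyl-ene reaction, oxidation and convex-face methylation.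

Key step: step 8

Locants: in the bicyclic compounds C1 is the ketal carbon, followed by O2, C3, C4, C5 (bridgehead CH), C6, C7, C8 and O9 (bridging oxygen). Dioxanone 12 is numbered O1, C2 (ketal carbon), O3, C4 (C=O), C5, C6.
Assumption: the carbinol centre made in step 15 is carried as a mixture of epimers, because step 16 removes it.

Step 1
Reactants: 1 methyl (S)-3-hydroxy-2-methylpropanoate
Product: 2 methyl (S)-3-[(tert-butyldimethylsilyl)oxy]-2-methylpropanoate
Conditions: TBSCl, imidazole, CH2Cl2, 0 °C to rt
Reagents that add atoms: tert-butyldimethylsilyl chloride, CC(C)(C)[Si](C)(C)Cl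
Why: Corey silylation (silyl ether protection) of the only hydroxyl group, which does not involve the stereocentre.

Step 2
Reactants: 2 methyl (S)-3-[(tert-butyldimethylsilyl)oxy]-2-methylpropanoate
Product: 3 (S)-3-[(tert-butyldimethylsilyl)oxy]-2-methylpropanal
Conditions: i-Bu2AlH (1.1 equiv), CH2Cl2, −78 °C; aq. work-up
Reagents that add atoms: none
Why: Partial hydride reduction of an ester, which stops at the aldehyde because the tetrahedral aluminium alkoxide survives at −78 °C, and the α-stereocentre is kept when 3 is used without chromatography.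

Step 3
Reactants: 3 (S)-3-[(tert-butyldimethylsilyl)oxy]-2-methylpropanal
Product: 5 (2S,3S,4S)-1-[(tert-butyldimethylsilyl)oxy]-2,4-dimethylhex-5-en-3-ol, via borate ester 4 (not isolated)
Conditions: (E)-crotyl-B(pin) (1.3 equiv), (S)-TRIP phosphoric acid (5 mol%), 4 Å MS, toluene, −30 °C; aq. NaHCO3
Reagents that add atoms: (E)-crotylboronic acid pinacol ester, C/C=C/CB1OC(C)(C)C(C)(C)O1
Why: Chiral-phosphoric-acid-catalysed crotylboration through a closed chair (Zimmerman–Traxler) transition state, in which the (E)-boronate gives the anti C3/C4 pair and the (S)-catalyst directs attack to the Si face of the aldehyde, which is also the Felkin face of 3 (matched case), so the 2,3-syn-3,4-anti triad results.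

Step 4
Reactants: 5 (2S,3S,4S)-1-[(tert-butyldimethylsilyl)oxy]-2,4-dimethylhex-5-en-3-ol
Product: 6 (2S,3S,4S)-2,4-dimethylhex-5-ene-1,3-diol
Conditions: camphorsulfonic acid (10 mol%), MeOH, 0 °C
Reagents that add atoms: none
Why: Acid-catalysed methanolysis (desilylation) of a primary TBS ether, mild enough for the homoallylic alcohol.

Step 5
Reactants: 6 (2S,3S,4S)-2,4-dimethylhex-5-ene-1,3-diol
Product: 8 (2R,3S,4S)-3-hydroxy-2,4-dimethylhex-5-enoic acid, via hydroxy aldehyde 7 (not isolated)
Conditions: TEMPO (20 mol%), PhI(OAc)2 (2.2 equiv), MeCN/H2O 1:1, rt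
Reagents that add atoms: water, O
Why: Oxoammonium (TEMPO) oxidation, which takes the primary alcohol much faster than the hindered secondary one and carries the aldehyde hydrate on to the acid without disturbing C2.

Step 6
Reactants: 9 pentan-3-one
Product: 10 2-methylpent-1-en-3-one
Conditions: (CH2O)n, i-Pr2NH·CF3CO2H (1 equiv), CF3CO2H (10 mol%), THF, reflux
Reagents that add atoms: paraformaldehyde (source of formaldehyde), C=O
Why: Mannich-type α-methylenation of a ketone (iminium aldol, then amine elimination), and the symmetric ketone can give only one mono-methylenated product.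

Step 7
Reactants: 8 (2R,3S,4S)-3-hydroxy-2,4-dimethylhex-5-enoic acid; 10 2-methylpent-1-en-3-one
Product: 12 (2S,5R,6S)-6-[(2S)-but-3-en-2-yl]-2-ethyl-5-methyl-2-(prop-1-en-2-yl)-1,3-dioxan-4-one, via bis-silyl derivative 11 (not isolated)
Conditions: (Me3Si)2NH, CH2Cl2, rt, concentrate; then 10 (1.5 equiv), TMSOTf (10 mol%), CH2Cl2, −78 °C; pyridine quench
Reagents that add atoms: hexamethyldisilazane, C[Si](C)(C)N[Si](C)(C)C (its silyl groups are carried only by 11)
Why: Noyori–Seebach silyl-transfer ketalization driven by formation of hexamethyldisiloxane, in which the silyl ether adds to the activated ketone, the oxocarbenium ion keeps the flat, wider isopropenyl group anti to C6, and kinetic chair-like capture by the silyl ester places that group equatorial and cis to the butenyl arm, which sets the (S) ketal carbon.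

Step 8
Reactants: 12 (2S,5R,6S)-6-[(2S)-but-3-en-2-yl]-2-ethyl-5-methyl-2-(prop-1-en-2-yl)-1,3-dioxan-4-one
Product: 13 (1S,4R,5S,6S)-1-ethyl-4,6,8-trimethyl-2,9-dioxabicyclo[3.3.1]non-7-en-3-one
Conditions: second-generation Hoveyda–Grubbs catalyst (5 mol%), toluene (5 mM), 70 °C, argon sparge
Reagents that add atoms: none
Why: The ruthenium alkylidene first exchanges with the unhindered vinyl group of the C6 arm, then adds to the isopropenyl group on C2 in a [2+2] step, and cycloreversion of the ruthenacyclobutane releases the trisubstituted C7=C8 olefin while ethene leaves the solution (Chauvin mechanism). The closest known reaction type is the ketal-tethered ring-closing metathesis used to make bridged bicyclic ketals from dienes held on one ketal ring. Ring B is closed as a six-membered ring with an endocyclic olefin that bridges the 1,3-related atoms C2 and C6 of ring A (C1 and C5 of 13), which demands the chair with both arms axial, and this chair is affordable because it turns the C5 methyl group from axial to equatorial. No stereocentre is formed, but closure is geometrically possible only when the isopropenyl group is cis to the butenyl arm, so the (S) ketal carbon set in step 7 is proof-read and any trans epimer stays behind unchanged. The step needs ring closure to win over dimerisation of the vinyl group, and this is secured by high dilution, by a 1,1-disubstituted partner that does not homodimerise and by the absence of any other olefin, since the side-chain alkene arrives only in step 15. The acyloxy ketal is left alone because the catalyst is neutral.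

Step 9
Reactants: 13 (1S,4R,5S,6S)-1-ethyl-4,6,8-trimethyl-2,9-dioxabicyclo[3.3.1]non-7-en-3-one
Product: 14 (1S,4R,5S,6S)-1-ethyl-4,6,8-trimethyl-3-methylidene-2,9-dioxabicyclo[3.3.1]non-7-ene
Conditions: Cp2TiMe2 (2.5 equiv), toluene, 70 °C, dark
Reagents that add atoms: dimethyltitanocene, C[Ti](C)(C1C=CC=C1)C1C=CC=C1
Why: Petasis methylenation of a lactone carbonyl by Cp2Ti=CH2, a neutral olefination with direct precedent on 1,3-dioxan-4-ones, so the ketal and the C4 stereocentre survive.

Step 10
Reactants: 15 (E)-2-methylpent-2-enal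
Product: 16 (E)-2-methylpent-2-en-1-ol
Conditions: NaBH4, MeOH, 0 °C
Reagents that add atoms: none
Why: Borohydride 1,2-reduction of an α-substituted enal, which leaves the E olefin untouched.

Step 11
Reactants: 16 (E)-2-methylpent-2-en-1-ol
Product: 17 (E)-1-bromo-2-methylpent-2-ene
Conditions: PBr3 (0.4 equiv), Et2O, 0 °C
Reagents that add atoms: phosphorus tribromide, BrP(Br)Br
Why: SN2-type bromination of a primary allylic alcohol through its phosphite ester, without allylic shift or loss of olefin geometry at 0 °C.

Step 12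
Reactants: 18 (S)-4-benzyl-3-propanoyl-1,3-oxazolidin-2-one; 17 (E)-1-bromo-2-methylpent-2-ene
Product: 20 (S)-4-benzyl-3-[(2R,4E)-2,4-dimethylhept-4-enoyl]-1,3-oxazolidin-2-one, via sodium enolate 19 (not isolated)
Conditions: NaN(SiMe3)2 (1.1 equiv), THF, −78 °C; then 17 (2 equiv), −78 to −40 °C
Reagents that add atoms: none
Why: Evans asymmetric alkylation, in which the chelated (Z)-sodium enolate is attacked by the allylic bromide on the face opposite to the benzyl group, which sets the (R) methyl-bearing centre.

Step 13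
Reactants: 20 (S)-4-benzyl-3-[(2R,4E)-2,4-dimethylhept-4-enoyl]-1,3-oxazolidin-2-one
Product: 21 (2R,4E)-2,4-dimethylhept-4-en-1-ol
Conditions: LiBH4, MeOH (1 equiv), Et2O, 0 °C
Reagents that add atoms: none
Why: Reductive cleavage of the N-acyl oxazolidinone (hydride attack at the exocyclic carbonyl), which proceeds without epimerisation.

Step 14
Reactants: 21 (2R,4E)-2,4-dimethylhept-4-en-1-ol
Product: 22 (2R,4E)-2,4-dimethylhept-4-enal
Conditions: TEMPO (10 mol%), PhI(OAc)2 (1.1 equiv), CH2Cl2, rt
Reagents that add atoms: none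
Why: TEMPO/PhI(OAc)2 oxidation of a primary alcohol, which stops at the aldehyde in dry CH2Cl2 and is neutral enough to keep the α-stereocentre.

Step 15
Reactants: 14 (1S,4R,5S,6S)-1-ethyl-4,6,8-trimethyl-3-methylidene-2,9-dioxabicyclo[3.3.1]non-7-ene; 22 (2R,4E)-2,4-dimethylhept-4-enal
Product: 23 (3R,5E)-1-[(1S,5S,6S)-1-ethyl-4,6,8-trimethyl-2,9-dioxabicyclo[3.3.1]nona-3,7-dien-3-yl]-3,5-dimethyloct-5-en-2-ol (both C2 epimers)
Conditions: Yb(fod)3 (10 mol%), CH2Cl2, rt
Reagents that add atoms: none
Why: Lewis-acid-catalysed carbonyl-ene reaction of an exocyclic enol ether, in which the nucleophilic methylene carbon bonds to the aldehyde while the axial exo hydrogen on C4 passes to oxygen in a six-membered transition state, so the double bond moves to C3=C4 in ring A and the new carbinol centre is of no consequence.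

Step 16
Reactants: 23 (3R,5E)-1-[(1S,5S,6S)-1-ethyl-4,6,8-trimethyl-2,9-dioxabicyclo[3.3.1]nona-3,7-dien-3-yl]-3,5-dimethyloct-5-en-2-ol (both C2 epimers)
Product: 24 (3R,5E)-1-[(1S,5S,6S)-1-ethyl-4,6,8-trimethyl-2,9-dioxabicyclo[3.3.1]nona-3,7-dien-3-yl]-3,5-dimethyloct-5-en-2-one
Conditions: Dess–Martin periodinane, pyridine, CH2Cl2, 0 °C
Reagents that add atoms: none
Why: Dess–Martin oxidation under pyridine buffer, which spares the enol ether, ketal and olefins, and a shift of the C3=C4 bond into conjugation would be harmless because both isomers give the same dienolate in step 17.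

Step 17
Reactants: 24 (3R,5E)-1-[(1S,5S,6S)-1-ethyl-4,6,8-trimethyl-2,9-dioxabicyclo[3.3.1]nona-3,7-dien-3-yl]-3,5-dimethyloct-5-en-2-one
Product: 26 (2S,4R,6E)-2-[(1S,5S,6S)-1-ethyl-4,6,8-trimethyl-2,9-dioxabicyclo[3.3.1]nona-3,7-dien-3-yl]-4,6-dimethylnon-6-en-3-one, via lithium dienolate 25 (not isolated)
Conditions: LiN(SiMe3)2 (1.05 equiv), THF/DMPU, −78 °C; MeI (5 equiv), −78 to −50 °C; cold AcOH/THF quench
Reagents that add atoms: iodomethane, CI
Why: α-Alkylation of an extended enolate, in which the base removes the doubly activated CH2 proton, the dienolate is s-trans (its vinylic hydrogen lies next to the C4 methyl group), and iodomethane attacks the α-carbon from the convex face turned away from ring B, which sets the (S) centre.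

Compound list
1 | methyl (S)-3-hydroxy-2-methylpropanoate | COC(=O)[C@@H](C)CO | starting material
2 | methyl (S)-3-[(tert-butyldimethylsilyl)oxy]-2-methylpropanoate | COC(=O)[C@@H](C)CO[Si](C)(C)C(C)(C)C | intermediate
3 | (S)-3-[(tert-butyldimethylsilyl)oxy]-2-methylpropanal | O=C[C@@H](C)CO[Si](C)(C)C(C)(C)C | intermediate
4 | pinacol borate ester of 5 (not isolated) | C=C[C@H](C)[C@H](OB1OC(C)(C)C(C)(C)O1)[C@@H](C)CO[Si](C)(C)C(C)(C)C | intermediate
5 | (2S,3S,4S)-1-[(tert-butyldimethylsilyl)oxy]-2,4-dimethylhex-5-en-3-ol | C=C[C@H](C)[C@H](O)[C@@H](C)CO[Si](C)(C)C(C)(C)C | intermediate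
6 | (2S,3S,4S)-2,4-dimethylhex-5-ene-1,3-diol | C=C[C@H](C)[C@H](O)[C@@H](C)CO | intermediate
7 | (2R,3S,4S)-3-hydroxy-2,4-dimethylhex-5-enal (not isolated) | C=C[C@H](C)[C@H](O)[C@@H](C)C=O | intermediate
8 | (2R,3S,4S)-3-hydroxy-2,4-dimethylhex-5-enoic acid | C=C[C@H](C)[C@H](O)[C@@H](C)C(=O)O | intermediate
9 | pentan-3-one | CCC(=O)CC | starting material
10 | 2-methylpent-1-en-3-one | C=C(C)C(=O)CC | intermediate
11 | trimethylsilyl (2R,3S,4S)-2,4-dimethyl-3-[(trimethylsilyl)oxy]hex-5-enoate (not isolated) | C=C[C@H](C)[C@H](O[Si](C)(C)C)[C@@H](C)C(=O)O[Si](C)(C)C | intermediate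
12 | (2S,5R,6S)-6-[(2S)-but-3-en-2-yl]-2-ethyl-5-methyl-2-(prop-1-en-2-yl)-1,3-dioxan-4-one | O=C1[C@H](C)[C@H]([C@@H](C)C=C)O[C@@](CC)(O1)C(C)=C | intermediate
13 | (1S,4R,5S,6S)-1-ethyl-4,6,8-trimethyl-2,9-dioxabicyclo[3.3.1]non-7-en-3-one | O=C1[C@H](C)[C@H]2O[C@@](CC)(O1)C(C)=C[C@@H]2C | intermediate
14 | (1S,4R,5S,6S)-1-ethyl-4,6,8-trimethyl-3-methylidene-2,9-dioxabicyclo[3.3.1]non-7-ene | C=C1[C@H](C)[C@H]2O[C@@](CC)(O1)C(C)=C[C@@H]2C | intermediate
15 | (E)-2-methylpent-2-enal | CC/C=C(\C)C=O | starting material
16 | (E)-2-methylpent-2-en-1-ol | CC/C=C(\C)CO | intermediate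
17 | (E)-1-bromo-2-methylpent-2-ene | CC/C=C(\C)CBr | intermediate
18 | (S)-4-benzyl-3-propanoyl-1,3-oxazolidin-2-one | CCC(=O)N1[C@@H](Cc2ccccc2)COC1=O | starting material
19 | sodium (Z)-enolate of 18 (not isolated) | C/C=C(\[O-])N1[C@@H](Cc2ccccc2)COC1=O.[Na+] | intermediate
20 | (S)-4-benzyl-3-[(2R,4E)-2,4-dimethylhept-4-enoyl]-1,3-oxazolidin-2-one | CC/C=C(\C)C[C@@H](C)C(=O)N1[C@@H](Cc2ccccc2)COC1=O | intermediate
21 | (2R,4E)-2,4-dimethylhept-4-en-1-ol | CC/C=C(\C)C[C@@H](C)CO | intermediate
22 | (2R,4E)-2,4-dimethylhept-4-enal | CC/C=C(\C)C[C@@H](C)C=O | intermediate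
23 | (3R,5E)-1-[(1S,5S,6S)-1-ethyl-4,6,8-trimethyl-2,9-dioxabicyclo[3.3.1]nona-3,7-dien-3-yl]-3,5-dimethyloct-5-en-2-ol, both C2 epimers | CC/C=C(\C)C[C@@H](C)C(O)CC1=C(C)[C@H]2O[C@@](CC)(O1)C(C)=C[C@@H]2C | intermediate
24 | (3R,5E)-1-[(1S,5S,6S)-1-ethyl-4,6,8-trimethyl-2,9-dioxabicyclo[3.3.1]nona-3,7-dien-3-yl]-3,5-dimethyloct-5-en-2-one | CC/C=C(\C)C[C@@H](C)C(=O)CC1=C(C)[C@H]2O[C@@](CC)(O1)C(C)=C[C@@H]2C | intermediate
25 | lithium dienolate of 24 (not isolated) | CC/C=C(\C)C[C@@H](C)C([O-])=CC1=C(C)[C@H]2O[C@@](CC)(O1)C(C)=C[C@@H]2C.[Li+] | intermediate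
26 | (2S,4R,6E)-2-[(1S,5S,6S)-1-ethyl-4,6,8-trimethyl-2,9-dioxabicyclo[3.3.1]nona-3,7-dien-3-yl]-4,6-dimethylnon-6-en-3-one | CC/C=C(\C)C[C@@H](C)C(=O)[C@@H](C)C1=C(C)[C@H]2O[C@@](CC)(O1)C(C)=C[C@@H]2C | target

Total step count: 17.
Longest linear sequence: 11 steps (steps 1–5, 7–9 and 15–17).

Steps most likely to fail

**Step 15.**
- What may go wrong: the α-branched aldehyde may react too slowly. Traces of acid may shift the exocyclic double bond of 14 into the ring before any C–C bond forms. The Lewis acid may also ionise the ketal and start an oxygen-to-carbon rearrangement.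
- Fallback: cross-coupling replaces ene chemistry. It sets out from 13 and 22 and comes back at 24.
- Aldehyde 22 is treated with MeMgBr to give (3R,5E)-3,5-dimethyloct-5-en-2-ol F1.
- Dess–Martin oxidation turns F1 into (3R,5E)-3,5-dimethyloct-5-en-2-one F2.
- Lactone 13 is deprotonated with KN(SiMe3)2 at −78 °C and trapped with (PhO)2P(O)Cl as the ketene acetal diphenyl phosphate F3.
- The kinetic enolate of F2 (LiN(i-Pr)2, methyl side) is transmetallated with ZnCl2.
- This zinc enolate is coupled with F3 under Pd2(dba)3/P(t-Bu)3, a Negishi-type α-alkenylation on zerovalent palladium, to give 24.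

**Step 17.**
- What may go wrong: facial selectivity on the dienolate may be poor. Proton exchange between product and enolate may cause epimerisation and double methylation. Some O-alkylation may occur.
- Fallback: the methyl group is delivered as a cyclopropane carbon, so no basic enolate meets the product. It sets out from 24 and comes back at 26.
- Ketone 24 is converted with TMSOTf/Et3N into the trimethylsilyl dienol ether F4.
- Furukawa cyclopropanation (Et2Zn, CH2I2) takes the electron-rich silyl enol ether double bond from the convex face and gives the siloxycyclopropane F5.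
- The configuration of the siloxy carbon in F5 follows the enol ether geometry and is lost afterwards.
- K2CO3 in MeOH at 0 °C removes the silyl group, and the strained cyclopropanol opens at its CH2–C(O) bond. This leaves the CH2 carbon as the methyl group of 26.

**Step 7.**
- What may go wrong: the hindered conjugated ketone may ketalise sluggishly. The silyl triflate may trigger conjugate addition. Facial selectivity at the oxocarbenium ion may be poor.
- Fallback: equilibrium transketalisation is combined with sorting by the metathesis. It sets out from 8 and 10 and comes back at 12.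
- Ketone 10 is converted with HC(OMe)3 and catalytic TsOH in MeOH into 3,3-dimethoxy-2-methylpent-1-ene F6.
- F6 and acid 8 are warmed with catalytic pyridinium tosylate in benzene while methanol is distilled off. This gives 12 together with its ketal epimer F7 under thermodynamic control.
- The mixture is taken into step 8, where only 12 can cyclise.
- Recovered F7 is returned to the equilibration.

Further compounds
F1 | step 15 | (3R,5E)-3,5-dimethyloct-5-en-2-ol, both C2 epimers | CC/C=C(\C)C[C@@H](C)C(C)O
F2 | step 15 | (3R,5E)-3,5-dimethyloct-5-en-2-one | CC/C=C(\C)C[C@@H](C)C(C)=O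
F3 | step 15 | (1S,5S,6S)-1-ethyl-4,6,8-trimethyl-2,9-dioxabicyclo[3.3.1]nona-3,7-dien-3-yl diphenyl phosphate | O=P(Oc1ccccc1)(Oc1ccccc1)OC1=C(C)[C@H]2O[C@@](CC)(O1)C(C)=C[C@@H]2C
F4 | step 17 | trimethylsilyl dienol ether of 24 | CC/C=C(\C)C[C@@H](C)C(O[Si](C)(C)C)=CC1=C(C)[C@H]2O[C@@](CC)(O1)C(C)=C[C@@H]2C
F5 | step 17 | siloxycyclopropane from F4 | CC/C=C(\C)C[C@@H](C)C3(O[Si](C)(C)C)C[C@H]3C1=C(C)[C@H]2O[C@@](CC)(O1)C(C)=C[C@@H]2C
F6 | step 7 | 3,3-dimethoxy-2-methylpent-1-ene | C=C(C)C(CC)(OC)OC
F7 | step 7 | (2R,5R,6S)-6-[(2S)-but-3-en-2-yl]-2-ethyl-5-methyl-2-(prop-1-en-2-yl)-1,3-dioxan-4-one | O=C1[C@H](C)[C@H]([C@@H](C)C=C)O[C@](CC)(O1)C(C)=C
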